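If intermediate A fills within minutes and drains over hours, two rates describe its curve, and the east run, this very flask followed so far, offers a reading of each.

- east: substrate 0.081 M; partner 1.2 equiv; the very flask that is asked about, followed so far
- flask: substrate 0.081 M; partner 1.20 equiv; time 2.0 h

east run (percent of the substrate charged)

| time / min | intermediate A / % | target / % |
|---|---|---|
| 1.50 | 16.9 | 0.3 |
| 4.00 | 21.7 | 0 |
| 10.0 | 22.7 | 2.5 |
| 25.0 | 20.9 | 10.1 |
| 60.0 | 17.1 | 25.8 |

(readings scatter by 0.5 percentage points)

- the earlier runs were read with a standard deviation of 0.5 percentage points
- a reading or a percentage of target counts all its forms, free or not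

1. time, not beyond 2.0 h, at which the flask holds most intermediate A
2. the amount of intermediate A, in percent of the substrate charged, at that time
3. the first time at which intermediate A reaches 6.9%, in the same percent, in min

Between 10.0 min and 60.0 min intermediate A falls from 22.7% to 17.1%, which reads as

sag rate = ln(earlier amount / later amount) / interval = 0.00567 min⁻¹

This sag rate, the fraction of intermediate A lost per minute once filling is over, is the quantity to carry. Running it back to the start gives the plateau, and the reading at 1.50 min then gives the filling:

plateau = 24.0%

fill rate = ln(plateau / (plateau − reading)) / time = 0.810 min⁻¹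

The sag is far slower than the fill, by a factor of 143, so the east run looks like a pre-equilibrium, and the rate integrates in closed form:

amount = plateau × (exp(−sag rate × t) − exp(−fill rate × t))

peak time = ln(fill rate / sag rate) / (fill rate − sag rate) = 0.103 h

This reckoning puts the peak at 23.0% and, below the earliest reading and so less firmly, reaches 6.9% after 0.418 min.

The forecast gave 0.12 h, 22.8% and 0.43 min, holding that intermediate A “leaks slowly to target”.

The flask gives 0.108 h, 23.0% and 0.479 min.

    intermediate B → target (k = 0.0150 min⁻¹)
    partner → decomposed reagent (k = 0.0940 min⁻¹)
    crystals ⇌ target, rate k3*(cs3 - [target]) while solid is left; crystals form when [target] > cs3 (solubility = 18.0 mM, k = 0.830 min⁻¹)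
    substrate ⇌ intermediate A (K = 0.610, k = 0.170 min⁻¹)
    intermediate A ⇌ intermediate B (K = 1.80, k = 0.260 min⁻¹)

Carried from the reading at 10.0 min to 2.0 h, the sag rate gives 12.2%, and the flask holds 11.9% of intermediate A at that time. The reckoning has no term for partner, so it gives the same 12.2% for a neighbour flask charged with 0.480 equiv of partner in place of 1.20 equiv. That neighbour flask peaks at 23.0%, has 0% of its partner left at 2.00 h, and holds 11.9% of intermediate A.

The runs were generated by integration for substances that don't exist; scatter was added.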